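**Plan**

1. Retrosynthesis: after removal of two O-benzyl groups and one O-TBS group, the oxan-4-one ring (O1, aryl-bearing C2, C3, C4=O, C5, C6) is cut at C5–C6 and at O1–C2, and C2 is re-joined to C5. This gives the 3-arylcyclobutanone 4 (C2–C3–C4–C5) and the α-silyloxy aldehyde 10 (C6=O1 with the whole side chain).
2. Enabling feature: C2 is benzylic to the guaiacyl ring (ring oxygen para to C2) and stands 1,3 to the C4 carbonyl. In the four-membered ring C2–C3–C4–C5 the C2–C5 bond is therefore a strained donor–acceptor σ-bond that a Lewis acid can open to a benzylic cation/enolate 1,4-dipole.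
3. Forward: 4 from O-benzylvanillin (Wittig, dichloroketene [2+2], dechlorination); 10 from O-benzyl-L-tyrosine (diazotisation, esterification, silylation, DIBAL-H). Union of 4 and 10 inserts C6=O1 into the cyclobutanone, so the four-membered ring grows to the six-membered ring; desilylation and hydrogenolysis follow.
4. Stereochemistry: the carbinol carbon C1' (S) is the α-carbon of L-tyrosine (diazotisation with retention). C6 (R) comes from Felkin–Anh addition to the α-silyloxy aldehyde (1,2-anti). C2 (S) comes from chair ring closure and equilibration to the 2,6-cis oxanone.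

Key step: step 8

Remark: the target is read as (2S,6R,1'S), that is 2,6-cis on the ring with O1–C6 and the C1' oxygen anti; 4-(benzyloxy)-3-methoxybenzaldehyde and O-benzyl-L-tyrosine are taken as catalogue compounds.

**Route**

Step 1
Reactants: 1 4-(benzyloxy)-3-methoxybenzaldehyde
Product: 2 1-(benzyloxy)-4-ethenyl-2-methoxybenzene (4-benzyloxy-3-methoxystyrene)
Conditions: Ph3PCH3Br, KOtBu, THF, 0 °C to rt
Reagents that add atoms: methyltriphenylphosphonium bromide, C[P+](c1ccccc1)(c1ccccc1)c1ccccc1.[Br-]
Why: Wittig methylenation of an aromatic aldehyde by the unstabilised ylide made in the flask is a standard olefination driven by P=O formation, the benzyl and methyl ethers are inert to it, and no stereocentre is formed.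

Step 2
Reactants: 2 1-(benzyloxy)-4-ethenyl-2-methoxybenzene
Product: 3 rac-3-[4-(benzyloxy)-3-methoxyphenyl]-2,2-dichlorocyclobutan-1-one
Conditions: Cl3CCOCl, Zn–Cu couple, POCl3, Et2O, rt to reflux
Reagents that add atoms: trichloroacetyl chloride, ClC(Cl)(Cl)C(Cl)=O
Why: Thermal [2+2] cycloaddition of dichloroketene (made in the flask by zinc dechlorination of the acid chloride) to a styrene joins the carbonyl carbon to the terminal CH2 and the CCl2 carbon to the benzylic carbon, so only the 3-aryl isomer should form, while POCl3 ties up ZnCl2 to limit cationic polymerisation of the electron-rich alkene; the single stereocentre forms racemic and loses its stereogenic character in step 3.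

Step 3
Reactants: 3 rac-3-[4-(benzyloxy)-3-methoxyphenyl]-2,2-dichlorocyclobutan-1-one
Product: 4 3-[4-(benzyloxy)-3-methoxyphenyl]cyclobutan-1-one (achiral)
Conditions: Zn dust, AcOH, rt to 60 °C
Reagents that add atoms: none
Why: Reductive dechlorination of an α,α-dichlorocyclobutanone by zinc in acetic acid (zinc enolates that are protonated) is the standard completion of the dichloroketene route, ketone and ethers should survive, and the product has a mirror plane.

Step 4
Reactants: 5 O-benzyl-L-tyrosine
Product: 7 (S)-3-[4-(benzyloxy)phenyl]-2-hydroxypropanoic acid, via α-lactone 6 (not isolated)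
Conditions: NaNO2, 1 M aq. H2SO4, 1,4-dioxane, 0 °C to rt
Reagents that add atoms: water, O
Why: Diazotisation of an α-amino acid in aqueous acid replaces NH2 by OH with net retention, because the neighbouring carboxylate displaces N2 with inversion to the α-lactone 6 and water opens it with a second inversion, so the (S) centre of L-tyrosine becomes the (S)-carbinol centre of the target; the O-benzyl group prevents nitrosation of the phenol ring.

Step 5
Reactants: 7 (S)-3-[4-(benzyloxy)phenyl]-2-hydroxypropanoic acid
Product: 8 methyl (S)-3-[4-(benzyloxy)phenyl]-2-hydroxypropanoate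
Conditions: MeOH, cat. H2SO4, reflux
Reagents that add atoms: methanol, CO
Why: Fischer esterification under acid catalysis should leave the secondary alcohol, the aryl benzyl ether and the stereocentre (no enolisation under these conditions) unchanged.

Step 6
Reactants: 8 methyl (S)-3-[4-(benzyloxy)phenyl]-2-hydroxypropanoate
Product: 9 methyl (S)-3-[4-(benzyloxy)phenyl]-2-[(tert-butyldimethylsilyl)oxy]propanoate
Conditions: TBSCl, imidazole, DMF, rt
Reagents that add atoms: tert-butyldimethylsilyl chloride, CC(C)(C)[Si](C)(C)Cl
Why: Standard silylation of a secondary alcohol installs a bulky, non-chelating ether that is meant to enforce Felkin–Anh control in step 8 and to survive the Lewis acid at low temperature.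

Step 7
Reactants: 9 methyl (S)-3-[4-(benzyloxy)phenyl]-2-[(tert-butyldimethylsilyl)oxy]propanoate
Product: 10 (S)-3-[4-(benzyloxy)phenyl]-2-[(tert-butyldimethylsilyl)oxy]propanal
Conditions: DIBAL-H (1.1 equiv), CH2Cl2, −78 °C; MeOH, aq. Rochelle salt
Reagents that add atoms: none
Why: DIBAL-H reduction of an α-silyloxy ester at −78 °C stops at the tetrahedral aluminium hemiacetal, which releases the aldehyde only on work-up, so over-reduction and epimerisation of the α-centre should be avoided; the aldehyde is used at once without chromatography.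

Step 8
Reactants: 4 3-[4-(benzyloxy)-3-methoxyphenyl]cyclobutan-1-one; 10 (S)-3-[4-(benzyloxy)phenyl]-2-[(tert-butyldimethylsilyl)oxy]propanal
Product: 13 (2S,6R)-2-[4-(benzyloxy)-3-methoxyphenyl]-6-{(1S)-2-[4-(benzyloxy)phenyl]-1-[(tert-butyldimethylsilyl)oxy]ethyl}oxan-4-one, via BF3-bound 1,4-zwitterion 11 (not isolated), via aldolate cation 12 (not isolated)
Conditions: BF3·OEt2 (1.5 equiv), 4 Å MS, CH2Cl2, −78 to −20 °C; aq. NaHCO3
Reagents that add atoms: none
Why: Proposed new method: BF3 coordination to the cyclobutanone carbonyl should trigger heterolysis of the ring bond between the aryl-bearing carbon and an α-CH2 (the two such bonds are equivalent by symmetry), driven by release of ring strain and by the 4-benzyloxy-3-methoxyphenyl group, which carries the positive charge as a para-quinoid oxocarbenium ion, to give the zwitterion 11 (boron enolate plus benzylic cation); the enolate CH2 then adds to the aldehyde carbonyl of 10 (C5–C6 bond, aldolate 12) and the new alkoxide captures the benzylic cation (O1–C2 bond), so that C6=O1 is inserted into the four-membered ring, which grows by two atoms. The closest known reaction types are the Lewis-acid formal [4+2] cycloaddition of 3-alkoxycyclobutanones with aldehydes and the [4+2] annulation of aryl-substituted donor–acceptor cyclobutanes with aldehydes; what is new is that an electron-rich aryl group alone serves as the donor on a cyclobutanone. The six-membered ring closes by C–O bond formation in a 6-exo-trig sense (alkoxide oxygen onto the quinoid benzylic carbon, whose π-bond to the arene lies outside the new ring) through a chair transition state. C6 is set in the aldol event by Felkin–Anh (polar, non-chelate) addition to the α-silyloxy aldehyde, the monodentate BF3 and the bulky OTBS group excluding chelation, which should give the 1,2-anti relation, that is (6R) next to the (S)-carbinol carbon from L-tyrosine. C2 is set in the ring closure, with aryl and C6 side chain both equatorial in the chair, and because the electron-rich benzylic C2–O1 bond can re-ionise under the Lewis acid the diequatorial 2,6-cis isomer (2S) should also be the thermodynamic product. The selectivity needed is capture of the dipole by the aldehyde in preference to proton loss to the aryl enone, which the low temperature, the non-basic medium and the intramolecular nature of the final C–O closure should favour; an enone–aldol by-pass would still converge on the same ring by oxa-Michael closure.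

Step 9
Reactants: 13 (2S,6R)-2-[4-(benzyloxy)-3-methoxyphenyl]-6-{(1S)-2-[4-(benzyloxy)phenyl]-1-[(tert-butyldimethylsilyl)oxy]ethyl}oxan-4-one
Product: 14 (2S,6R)-2-[4-(benzyloxy)-3-methoxyphenyl]-6-{(1S)-2-[4-(benzyloxy)phenyl]-1-hydroxyethyl}oxan-4-one
Conditions: HF·pyridine, pyridine, THF, 0 °C to rt
Reagents that add atoms: none
Why: Fluoride-driven cleavage of the secondary silyl ether under weakly acidic buffered conditions should avoid base-induced retro-oxa-Michael opening of the β-alkoxy ketone and leaves the benzyl ethers and all stereocentres untouched.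

Step 10
Reactants: 14 (2S,6R)-2-[4-(benzyloxy)-3-methoxyphenyl]-6-{(1S)-2-[4-(benzyloxy)phenyl]-1-hydroxyethyl}oxan-4-one
Product: 15 (2S,6R)-2-(4-hydroxy-3-methoxyphenyl)-6-[(1S)-1-hydroxy-2-(4-hydroxyphenyl)ethyl]oxan-4-one
Conditions: H2 (1 atm), 10% Pd/C, EtOAc, rt
Reagents that add atoms: none
Why: Catalytic hydrogenolysis of aryl benzyl ethers over Pd/C under neutral conditions is much faster than cleavage of the cyclic benzylic C2–O1 ether or reduction of the ketone, so stopping after uptake of two equivalents of hydrogen should deliver the target with its three stereocentres unchanged.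

**Compound list**

1 | 4-(benzyloxy)-3-methoxybenzaldehyde | COc1cc(C=O)ccc1OCc1ccccc1 | starting material
2 | 1-(benzyloxy)-4-ethenyl-2-methoxybenzene | COc1cc(C=C)ccc1OCc1ccccc1 | intermediate
3 | rac-3-[4-(benzyloxy)-3-methoxyphenyl]-2,2-dichlorocyclobutan-1-one | COc1cc(C2CC(=O)C2(Cl)Cl)ccc1OCc1ccccc1 | intermediate
4 | 3-[4-(benzyloxy)-3-methoxyphenyl]cyclobutan-1-one | COc1cc(C2CC(=O)C2)ccc1OCc1ccccc1 | intermediate
5 | O-benzyl-L-tyrosine | N[C@@H](Cc1ccc(OCc2ccccc2)cc1)C(=O)O | starting material
6 | (R)-3-[4-(benzyloxy)benzyl]oxiran-2-one (α-lactone) | O1[C@H](Cc2ccc(OCc3ccccc3)cc2)C1=O | intermediate (not isolated)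
7 | (S)-3-[4-(benzyloxy)phenyl]-2-hydroxypropanoic acid | O[C@@H](Cc1ccc(OCc2ccccc2)cc1)C(=O)O | intermediate
8 | methyl (S)-3-[4-(benzyloxy)phenyl]-2-hydroxypropanoate | O[C@@H](Cc1ccc(OCc2ccccc2)cc1)C(=O)OC | intermediate
9 | methyl (S)-3-[4-(benzyloxy)phenyl]-2-[(tert-butyldimethylsilyl)oxy]propanoate | CC(C)(C)[Si](C)(C)O[C@@H](Cc1ccc(OCc2ccccc2)cc1)C(=O)OC | intermediate
10 | (S)-3-[4-(benzyloxy)phenyl]-2-[(tert-butyldimethylsilyl)oxy]propanal | CC(C)(C)[Si](C)(C)O[C@@H](Cc1ccc(OCc2ccccc2)cc1)C=O | intermediate
11 | BF3-bound 1,4-zwitterion: 1-[4-(benzyloxy)-3-methoxyphenyl]-3-(trifluoroboranuidyloxy)but-3-en-1-ylium | C=C(O[B-](F)(F)F)C[CH+]c1ccc(OCc2ccccc2)c(OC)c1 | intermediate (not isolated)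
12 | aldolate cation: (5R,6S)-1-[4-(benzyloxy)-3-methoxyphenyl]-7-[4-(benzyloxy)phenyl]-6-[(tert-butyldimethylsilyl)oxy]-3-oxo-5-(trifluoroboranuidyloxy)heptan-1-ylium | COc1cc([CH+]CC(=O)C[C@H]([C@@H](O[Si](C)(C)C(C)(C)C)Cc2ccc(OCc3ccccc3)cc2)O[B-](F)(F)F)ccc1OCc1ccccc1 | intermediate (not isolated)
13 | (2S,6R)-2-[4-(benzyloxy)-3-methoxyphenyl]-6-{(1S)-2-[4-(benzyloxy)phenyl]-1-[(tert-butyldimethylsilyl)oxy]ethyl}oxan-4-one | COc1cc([C@@H]2CC(=O)C[C@H]([C@@H](O[Si](C)(C)C(C)(C)C)Cc3ccc(OCc4ccccc4)cc3)O2)ccc1OCc1ccccc1 | intermediate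
14 | (2S,6R)-2-[4-(benzyloxy)-3-methoxyphenyl]-6-{(1S)-2-[4-(benzyloxy)phenyl]-1-hydroxyethyl}oxan-4-one | COc1cc([C@@H]2CC(=O)C[C@H]([C@@H](O)Cc3ccc(OCc4ccccc4)cc3)O2)ccc1OCc1ccccc1 | intermediate
15 | (2S,6R)-2-(4-hydroxy-3-methoxyphenyl)-6-[(1S)-1-hydroxy-2-(4-hydroxyphenyl)ethyl]oxan-4-one | COc1cc([C@@H]2CC(=O)C[C@H]([C@@H](O)Cc3ccc(O)cc3)O2)ccc1O | target

**Summary**

Total step count: 10.
Longest linear sequence: 7 steps (5 to 15, steps 4–10); the cyclobutanone branch (steps 1–3) joins at step 8.

Steps most likely to fail:

1. Step 8 (Proposed new method). The aryl donor may be too weak for ring opening at low temperature, the benzylic cation may lose a proton to the aryl enone before the aldehyde is captured, facial selectivity at the aldehyde may be eroded, or the silyl ether may be lost to the Lewis acid. The fallback uses known chemistry, sets out from 1 and 10, and returns to the route at 13. Claisen–Schmidt condensation of 1 with acetone (aq. NaOH) gives (E)-4-[4-(benzyloxy)-3-methoxyphenyl]but-3-en-2-one F1. Soft enolisation (TMSOTf, Et3N, CH2Cl2, 0 °C) gives {[(3E)-4-[4-(benzyloxy)-3-methoxyphenyl]buta-1,3-dien-2-yl]oxy}trimethylsilane F2. Mukaiyama aldol addition of F2 to 10 (BF3·OEt2, CH2Cl2, −78 °C, Felkin–Anh control) gives (1E,5R,6S)-1-[4-(benzyloxy)-3-methoxyphenyl]-7-[4-(benzyloxy)phenyl]-6-[(tert-butyldimethylsilyl)oxy]-5-hydroxyhept-1-en-3-one F3. A 6-endo-trig oxa-Michael cyclisation under equilibrating conditions (cat. DBU, CH2Cl2, rt) should then close the 2,6-cis oxanone 13.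

2. Step 2. Cationic polymerisation of the electron-rich styrene by zinc chloride, or acid-induced ring opening of the labile dichlorocyclobutanone during isolation, may erode the material. The fallback sets out from 2 and returns at 4, by-passing 3. A keteniminium [2+2] cycloaddition (N,N-dimethylacetamide, Tf2O, 2,4,6-collidine, 1,2-dichloroethane, reflux) gives N-{3-[4-(benzyloxy)-3-methoxyphenyl]cyclobutylidene}-N-methylmethanaminium triflate F4, which is hydrolysed in the same flask (aq. NaHCO3) to 4.

3. Step 7. Over-reduction to the primary alcohol, or epimerisation of the α-silyloxy aldehyde during work-up, may occur. The fallback sets out from 9 and returns at 10. Full reduction (excess DIBAL-H, CH2Cl2, −78 to 0 °C) gives (S)-3-[4-(benzyloxy)phenyl]-2-[(tert-butyldimethylsilyl)oxy]propan-1-ol F5, which is re-oxidised under non-basic conditions (Dess–Martin periodinane, NaHCO3, CH2Cl2) to 10.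

**Further compounds**

F1 | step 8 | (E)-4-[4-(benzyloxy)-3-methoxyphenyl]but-3-en-2-one | CC(=O)/C=C/c1ccc(OCc2ccccc2)c(OC)c1
F2 | step 8 | {[(3E)-4-[4-(benzyloxy)-3-methoxyphenyl]buta-1,3-dien-2-yl]oxy}trimethylsilane | C=C(O[Si](C)(C)C)/C=C/c1ccc(OCc2ccccc2)c(OC)c1
F3 | step 8 | (1E,5R,6S)-1-[4-(benzyloxy)-3-methoxyphenyl]-7-[4-(benzyloxy)phenyl]-6-[(tert-butyldimethylsilyl)oxy]-5-hydroxyhept-1-en-3-one | COc1cc(/C=C/C(=O)C[C@H]([C@@H](O[Si](C)(C)C(C)(C)C)Cc2ccc(OCc3ccccc3)cc2)O)ccc1OCc1ccccc1
F4 | step 2 | N-{3-[4-(benzyloxy)-3-methoxyphenyl]cyclobutylidene}-N-methylmethanaminium triflate | C[N+](C)=C1CC(c2ccc(OCc3ccccc3)c(OC)c2)C1.[O-]S(=O)(=O)C(F)(F)F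
F5 | step 7 | (S)-3-[4-(benzyloxy)phenyl]-2-[(tert-butyldimethylsilyl)oxy]propan-1-ol | CC(C)(C)[Si](C)(C)O[C@@H](Cc1ccc(OCc2ccccc2)cc1)CO
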